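**Retrosynthetic overview**
1. Target ⇐ global desilylation of a silyl-protected eudesmane that already carries the 8-acetate and the α-methylene ester.
2. Both rings form in one Lewis-acid operation from an acyclic epoxide: ring A first (C5–C10 bond, enol silane onto the ionising epoxide), then ring B (C6–C7 bond, allylsilane onto the C6 oxocarbenium ion just formed).
3. The acyclic precursor ⇐ Shi epoxidation (C1, C10), then vinyl → aldehyde → enol silane.
4. The C8 acetate and the acrylate-bearing allylsilane ⇐ proline-catalysed α-aminoxylation/HWE olefination of a γ,δ-unsaturated aldehyde.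
5. That aldehyde ⇐ (R)-linalool (supplies C4) by allylic oxidation, bromination and two-carbon homologation.

Assumption: positions are labelled with eudesmane numbering (C1–C15) in all intermediates; TBS = tert-butyldimethylsilyl, TMS = trimethylsilyl; commercial (R)-(−)-linalool of high ee is used.

**Route**

Step 1
Reactants: 1 (R)-(−)-linalool; 2 tert-butyldimethylsilyl trifluoromethanesulfonate (TBSOTf)
Product: 3 (3R)-3-(tert-butyldimethylsilyloxy)-3,7-dimethylocta-1,6-diene
Conditions: TBSOTf, 2,6-lutidine, CH2Cl2, 0 °C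
Reagents that add atoms: TBSOTf CC(C)(C)[Si](C)(C)OS(=O)(=O)C(F)(F)F
Why: O-silylation of the tertiary allylic alcohol with a silyl triflate and a hindered base proceeds without ionisation, so the chiral-pool stereocentre (future C4, 4α-O/4β-Me) is kept.

Step 2
Reactants: 3; 4 tert-butyl hydroperoxide
Product: 5 (2E,6R)-6-(tert-butyldimethylsilyloxy)-2,6-dimethylocta-2,7-dien-1-ol
Conditions: SeO2 (0.1 equiv), t-BuOOH, salicylic acid (0.1 equiv), CH2Cl2, rt
Reagents that add atoms: tert-butyl hydroperoxide CC(C)(C)OO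
Why: SeO2-catalysed allylic oxidation (ene reaction then 2,3-sigmatropic shift) hydroxylates the (E)-methyl group of the gem-dimethyl alkene, and the vinyl group has no allylic C–H.

Step 3
Reactants: 5; 6 carbon tetrabromide
Product: 7 (2E,6R)-1-bromo-6-(tert-butyldimethylsilyloxy)-2,6-dimethylocta-2,7-diene
Conditions: CBr4, PPh3, 2,6-lutidine, CH2Cl2, −20 °C
Reagents that add atoms: carbon tetrabromide BrC(Br)(Br)Br
Why: Appel bromination of the primary allylic alcohol is an SN2 process that keeps the E geometry.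

Step 4
Reactants: 7; 8 acetaldehyde N,N-dimethylhydrazone; 9 water
Product: 11 (4E,8R)-8-(tert-butyldimethylsilyloxy)-4,8-dimethyldeca-4,9-dienal, via alkylated dimethylhydrazone 10 (not isolated)
Conditions: 8, LiN(i-Pr)2, THF, 0 °C; then 7, −78 → 0 °C; then aq. oxalic acid, Et2O, rt
Reagents that add atoms: acetaldehyde N,N-dimethylhydrazone CC=NN(C)C; water O
Why: Aza-enolate alkylation (Corey–Enders type) attacks the primary allylic bromide by SN2 and mild hydrolysis frees the aldehyde, adding C8 and C7 without touching the E alkene.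

Step 5
Reactants: 12 trimethyl phosphonoacetate; 13 (iodomethyl)trimethylsilane
Product: 14 methyl 2-(dimethoxyphosphoryl)-3-(trimethylsilyl)propanoate (racemic)
Conditions: NaH, DME, 0 °C; then 13, 70 °C
Reagents that add atoms: (iodomethyl)trimethylsilane C[Si](C)(C)CI
Why: C-alkylation of the sodium phosphonoacetate anion by the primary α-silyl iodide gives the HWE reagent that carries the future C13 silane.

Step 6
Reactants: 11; 15 nitrosobenzene; 14
Product: 17 methyl (2Z,4S,6E,10R)-10-(tert-butyldimethylsilyloxy)-6,10-dimethyl-4-(N-phenylaminooxy)-2-[(trimethylsilyl)methyl]dodeca-2,6,11-trienoate, via α-aminoxy aldehyde 16 (not isolated)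
Conditions: D-proline (0.25 equiv), PhNO, MeCN, −20 °C; then 14, LiCl, DBU, 0 °C
Reagents that add atoms: nitrosobenzene O=Nc1ccccc1; methyl 2-(dimethoxyphosphoryl)-3-(trimethylsilyl)propanoate COC(=O)C(C[Si](C)(C)C)P(=O)(OC)OC
Why: Proline-catalysed enamine α-aminoxylation (O-nitroso aldol) sets C8 under catalyst control (D-proline gives the S centre, the future 8α-oxygen), and Masamune–Roush HWE olefination in the same flask traps the labile aldehyde as the enoate with C8 trans to the ester.

Step 7
Reactants: 17; 18 acetic anhydride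
Product: 20 methyl (2Z,4S,6E,10R)-4-acetoxy-10-(tert-butyldimethylsilyloxy)-6,10-dimethyl-2-[(trimethylsilyl)methyl]dodeca-2,6,11-trienoate, via allylic alcohol 19 (not isolated)
Conditions: Cu(OAc)2·H2O (0.3 equiv), EtOH, rt; evaporate; then Ac2O, pyridine, DMAP (cat.), CH2Cl2, 0 °C
Reagents that add atoms: acetic anhydride CC(=O)OC(C)=O
Why: Copper-catalysed N–O cleavage frees the C8 hydroxyl without touching the stereocentre, and acylation installs the target's acetate while no other free hydroxyl is present.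

Step 8
Reactants: 20; 21 potassium peroxymonosulfate KHSO5
Product: 22 methyl (2Z,4S)-4-acetoxy-5-[(2R,3R)-3-[(3R)-3-(tert-butyldimethylsilyloxy)-3-methylpent-4-en-1-yl]-2-methyloxiran-2-yl]-2-[(trimethylsilyl)methyl]pent-2-enoate
Conditions: D-fructose-derived Shi ketone (0.3 equiv), KHSO5 (as 2KHSO5·KHSO4·K2SO4), K2CO3, Bu4NHSO4, aq. Na2B4O7 buffer (pH 10.5), MeCN–dimethoxymethane–H2O, 0 °C
Reagents that add atoms: potassium peroxymonosulfate [K+].[O-]S(=O)(=O)OO
Why: Shi asymmetric epoxidation oxidises only the electron-rich trisubstituted alkene (the hindered vinyl group and the ester-conjugated alkene are inert) through the spiro transition state and gives the (R,R)-epoxide that becomes C1 and C10.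

Step 9
Reactants: 22; 23 sodium perborate tetrahydrate NaBO3·4H2O
Product: 24 methyl (2Z,4S)-4-acetoxy-5-[(2R,3R)-3-[(3R)-3-(tert-butyldimethylsilyloxy)-5-hydroxy-3-methylpentyl]-2-methyloxiran-2-yl]-2-[(trimethylsilyl)methyl]pent-2-enoate
Conditions: 9-BBN (1.5 equiv), THF, 0 °C → rt; then NaBO3·4H2O, H2O, rt
Reagents that add atoms: sodium perborate [Na+].[O-]OB=O
Why: Anti-Markovnikov hydroboration–oxidation with the bulky borane selects the monosubstituted vinyl group over the conjugated alkene, and perborate oxidation spares the epoxide and the acetate.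

Step 10
Reactants: 24
Product: 25 methyl (2Z,4S)-4-acetoxy-5-[(2R,3R)-3-[(3R)-3-(tert-butyldimethylsilyloxy)-3-methyl-5-oxopentyl]-2-methyloxiran-2-yl]-2-[(trimethylsilyl)methyl]pent-2-enoate
Conditions: Dess–Martin periodinane, NaHCO3, CH2Cl2, 0 °C → rt
Reagents that add atoms: none
Why: Buffered Dess–Martin oxidation gives the β-silyloxy aldehyde (C6) under neutral conditions that leave the epoxide and the allylsilane intact.

Step 11
Reactants: 25; 2 TBSOTf
Product: 26 methyl (2Z,4S)-4-acetoxy-5-[(2R,3R)-3-[(3R,4E)-3,5-bis(tert-butyldimethylsilyloxy)-3-methylpent-4-en-1-yl]-2-methyloxiran-2-yl]-2-[(trimethylsilyl)methyl]pent-2-enoate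
Conditions: TBSOTf (1.2 equiv), Et3N (2 equiv), CH2Cl2, −78 °C
Reagents that add atoms: TBSOTf CC(C)(C)[Si](C)(C)OS(=O)(=O)C(F)(F)F
Why: Soft enolisation (O-silylation then deprotonation by the amine) turns the aldehyde into its E enol silane at a temperature where the amine-buffered silyl triflate does not open the epoxide and no free enolate can expel the β-silyloxy group.

Step 12
Reactants: 26
Product: 28 methyl 8α-acetoxy-4α,6α-bis(tert-butyldimethylsilyloxy)-1β-hydroxy-5α,7αH-eudesm-11(13)-en-12-oate, via ring-A oxocarbenium zwitterion 27 (not isolated)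
Conditions: MeAlCl2 (2.5 equiv), CH2Cl2, −78 → −40 °C; then Et3N, aq. NaHCO3
Reagents that add atoms: none
Why: Proposed new method: MeAlCl2 ionises the epoxide at the tertiary carbon C10 with anti participation of the enol-silane carbon C5 through a chair transition state (closest known reaction type: Lewis-acid-initiated epoxy-polyene cyclisation terminated by a silyl enol ether), which closes ring A with retention at C1 (1β-OH), inversion at C10 (10β-Me) and an equatorial C5–C6 bond (5α-H); because the enol silane sits inside the chain, the resulting C6 silyloxocarbenium ion is an electrophile that is trapped at once by the γ-carbon C7 of the tethered 2-(silylmethyl)acrylate (closest known reaction type: intramolecular Hosomi–Sakurai allylation of ω-formyl 2-(silylmethyl)alkenoates), closing ring B through a chair in which O6, the C7 side chain and the preset 8-OAc are all equatorial (the 6β face is blocked by the axial methyl groups on C4 and C10) and releasing the α-methylene ester on loss of the TMS group.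

Step 13
Reactants: 28
Product: 29 methyl 8α-acetoxy-1β,4α,6α-trihydroxy-5α,7αH-eudesm-11(13)-en-12-oate (CNP0272656.1)
Conditions: HF·pyridine, pyridine, THF, 0 °C → rt
Reagents that add atoms: none
Why: Buffered fluoride desilylation removes both TBS ethers without acyl migration, lactonisation onto the methyl ester or loss of the tertiary alcohol, and no stereocentre is touched.

**Compound list**
1 | (R)-(−)-linalool | C=C[C@](C)(O)CCC=C(C)C | starting material
2 | tert-butyldimethylsilyl trifluoromethanesulfonate | CC(C)(C)[Si](C)(C)OS(=O)(=O)C(F)(F)F | starting material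
3 | (3R)-3-(tert-butyldimethylsilyloxy)-3,7-dimethylocta-1,6-diene | C=C[C@](C)(O[Si](C)(C)C(C)(C)C)CCC=C(C)C | intermediate
4 | tert-butyl hydroperoxide | CC(C)(C)OO | starting material
5 | (2E,6R)-6-(tert-butyldimethylsilyloxy)-2,6-dimethylocta-2,7-dien-1-ol | C=C[C@](C)(O[Si](C)(C)C(C)(C)C)CC/C=C(\C)CO | intermediate
6 | carbon tetrabromide | BrC(Br)(Br)Br | starting material
7 | (2E,6R)-1-bromo-6-(tert-butyldimethylsilyloxy)-2,6-dimethylocta-2,7-diene | C=C[C@](C)(O[Si](C)(C)C(C)(C)C)CC/C=C(\C)CBr | intermediate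
8 | acetaldehyde N,N-dimethylhydrazone | CC=NN(C)C | starting material
9 | water | O | starting material
10 | N,N-dimethylhydrazone of aldehyde 11 | C=C[C@](C)(O[Si](C)(C)C(C)(C)C)CC/C=C(\C)CCC=NN(C)C | intermediate
11 | (4E,8R)-8-(tert-butyldimethylsilyloxy)-4,8-dimethyldeca-4,9-dienal | C=C[C@](C)(O[Si](C)(C)C(C)(C)C)CC/C=C(\C)CCC=O | intermediate
12 | trimethyl phosphonoacetate | COC(=O)CP(=O)(OC)OC | starting material
13 | (iodomethyl)trimethylsilane | C[Si](C)(C)CI | starting material
14 | methyl 2-(dimethoxyphosphoryl)-3-(trimethylsilyl)propanoate (racemic) | COC(=O)C(C[Si](C)(C)C)P(=O)(OC)OC | intermediate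
15 | nitrosobenzene | O=Nc1ccccc1 | starting material
16 | (2S,4E,8R)-8-(tert-butyldimethylsilyloxy)-4,8-dimethyl-2-(N-phenylaminooxy)deca-4,9-dienal | C=C[C@](C)(O[Si](C)(C)C(C)(C)C)CC/C=C(\C)C[C@H](ONc1ccccc1)C=O | intermediate
17 | methyl (2Z,4S,6E,10R)-10-(tert-butyldimethylsilyloxy)-6,10-dimethyl-4-(N-phenylaminooxy)-2-[(trimethylsilyl)methyl]dodeca-2,6,11-trienoate | C=C[C@](C)(O[Si](C)(C)C(C)(C)C)CC/C=C(\C)C[C@H](ONc1ccccc1)/C=C(\C[Si](C)(C)C)C(=O)OC | intermediate
18 | acetic anhydride | CC(=O)OC(C)=O | starting material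
19 | methyl (2Z,4S,6E,10R)-10-(tert-butyldimethylsilyloxy)-4-hydroxy-6,10-dimethyl-2-[(trimethylsilyl)methyl]dodeca-2,6,11-trienoate | C=C[C@](C)(O[Si](C)(C)C(C)(C)C)CC/C=C(\C)C[C@H](O)/C=C(\C[Si](C)(C)C)C(=O)OC | intermediate
20 | methyl (2Z,4S,6E,10R)-4-acetoxy-10-(tert-butyldimethylsilyloxy)-6,10-dimethyl-2-[(trimethylsilyl)methyl]dodeca-2,6,11-trienoate | C=C[C@](C)(O[Si](C)(C)C(C)(C)C)CC/C=C(\C)C[C@H](OC(C)=O)/C=C(\C[Si](C)(C)C)C(=O)OC | intermediate
21 | potassium peroxymonosulfate KHSO5 | [K+].[O-]S(=O)(=O)OO | starting material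
22 | (1R,10R)-epoxide of 20 (name in step 8) | C=C[C@](C)(O[Si](C)(C)C(C)(C)C)CC[C@H]1O[C@]1(C)C[C@H](OC(C)=O)/C=C(\C[Si](C)(C)C)C(=O)OC | intermediate
23 | sodium perborate tetrahydrate NaBO3·4H2O | [Na+].[O-]OB=O | starting material
24 | C6 primary alcohol (name in step 9) | OCC[C@](C)(O[Si](C)(C)C(C)(C)C)CC[C@H]1O[C@]1(C)C[C@H](OC(C)=O)/C=C(\C[Si](C)(C)C)C(=O)OC | intermediate
25 | C6 aldehyde (name in step 10) | O=CC[C@](C)(O[Si](C)(C)C(C)(C)C)CC[C@H]1O[C@]1(C)C[C@H](OC(C)=O)/C=C(\C[Si](C)(C)C)C(=O)OC | intermediate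
26 | (E)-enol silane cyclisation precursor (name in step 11) | CC(C)(C)[Si](C)(C)O/C=C/[C@](C)(O[Si](C)(C)C(C)(C)C)CC[C@H]1O[C@]1(C)C[C@H](OC(C)=O)/C=C(\C[Si](C)(C)C)C(=O)OC | intermediate
27 | ring-A oxocarbenium zwitterion: ring A closed (1β-O–Al, 4α-OTBS, 4β-Me, 5α-H, 10β-Me), C6 as O-silyl oxocarbenium, C9–C13 allylsilane chain on C10 | C[Al-](Cl)(Cl)O[C@@H]1CC[C@@](C)(O[Si](C)(C)C(C)(C)C)[C@H](C=[O+][Si](C)(C)C(C)(C)C)[C@@]1(C)C[C@H](OC(C)=O)/C=C(\C[Si](C)(C)C)C(=O)OC | intermediate
28 | methyl 8α-acetoxy-4α,6α-bis(tert-butyldimethylsilyloxy)-1β-hydroxy-5α,7αH-eudesm-11(13)-en-12-oate | C=C(C(=O)OC)[C@H]1[C@H](O[Si](C)(C)C(C)(C)C)[C@@H]2[C@@](C)(C[C@@H]1OC(C)=O)[C@H](O)CC[C@@]2(C)O[Si](C)(C)C(C)(C)C | intermediate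
29 | methyl 8α-acetoxy-1β,4α,6α-trihydroxy-5α,7αH-eudesm-11(13)-en-12-oate (CNP0272656.1) | C=C(C(=O)OC)[C@H]1[C@H](O)[C@@H]2[C@@](C)(C[C@@H]1OC(C)=O)[C@H](O)CC[C@@]2(C)O | target

**Step count**
Total step count: 13 (12 in the main line plus step 5, which makes reagent 14).
Longest linear sequence: 12 steps (steps 1–4 and 6–13).

**Three steps most likely to fail**

Step 12 (the two-ring relay). The risks are these:
- the ester-bearing allylsilane is a weak nucleophile and may not trap the C6 oxocarbenium ion;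
- the 8-acetate or the C4 silyl ether may intercept the C10 cation;
- the facial selectivity at C5 is argued from a chair model, not proven.

Fallback: give up the relay and close the rings one at a time. Setting out from 26, brief exposure to MeAlCl2 (1.1 equiv, CH2Cl2, −95 °C, Et3N quench) should stop after the first closure and give the ring-A hydroxy aldehyde F1. A separate intramolecular Hosomi–Sakurai reaction of F1 with TiCl4 (CH2Cl2, −78 °C) then closes ring B to give the 1β,6α-diol 4-O-silyl ether F2. HF·pyridine converts F2 into 29, where the route is rejoined.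

Step 11 (enol silane formation beside the epoxide). The silyl triflate may open the trisubstituted epoxide, or the β-silyloxy aldehyde may eliminate to an enal. Fallback: do not isolate an enol silane and let the silyl triflate do both jobs. Setting out from 25, TBSOTf (2.5 equiv) with 2,6-di-tert-butyl-4-methylpyridine (CH2Cl2, −78 → −30 °C) forms the enol silane in the flask. The excess silyl triflate then activates the epoxide, so the same ring A then ring B relay runs with silicon as the only Lewis acid and gives the tris-silyl ether F3. HF·pyridine (as in step 13) gives 29, where the route is rejoined.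

Step 6 (aminoxylation/HWE). The aldehyde must be used as the limiting reagent, the α-aminoxy aldehyde is labile, and the α-branched phosphonate is sluggish and may give E/Z mixtures. Fallback: set C8 by auxiliary-controlled glycolate alkylation, setting out from bromide 7.
- (R)-4-Benzyl-2-oxazolidinone is N-acylated (n-BuLi, (4-methoxybenzyloxy)acetyl chloride, THF, −78 °C) to the glycolyl imide F4.
- Its sodium enolate (NaN(SiMe3)2, THF, −78 °C) is alkylated by 7 on the face away from the benzyl group to give the (S)-configured alkylated imide F5.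
- LiBH4 (THF, MeOH, 0 °C) removes the auxiliary to give the primary alcohol F6.
- Dess–Martin oxidation followed in the same flask by HWE reaction with 14 (LiCl, DBU) gives the PMB-protected enoate F7.
- DDQ (CH2Cl2, pH 7 buffer) unveils the alcohol 19, where the route is rejoined (acetylation as in step 7 gives 20).

**Further compounds**
F1 | step 12 | ring-A hydroxy aldehyde: 1β-OH, 4α-OTBS, 4β-Me, 5α-H, 10β-Me cyclohexane with CHO (C6) on C5 and the (8S)-acetoxy (Z)-allylsilane ester chain on C10 | O[C@@H]1CC[C@@](C)(O[Si](C)(C)C(C)(C)C)[C@H](C=O)[C@@]1(C)C[C@H](OC(C)=O)/C=C(\C[Si](C)(C)C)C(=O)OC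
F2 | step 12 | methyl 8α-acetoxy-4α-(tert-butyldimethylsilyloxy)-1β,6α-dihydroxy-5α,7αH-eudesm-11(13)-en-12-oate | C=C(C(=O)OC)[C@H]1[C@H](O)[C@@H]2[C@@](C)(C[C@@H]1OC(C)=O)[C@H](O)CC[C@@]2(C)O[Si](C)(C)C(C)(C)C
F3 | step 11 | methyl 8α-acetoxy-1β,4α,6α-tris(tert-butyldimethylsilyloxy)-5α,7αH-eudesm-11(13)-en-12-oate | C=C(C(=O)OC)[C@H]1[C@H](O[Si](C)(C)C(C)(C)C)[C@@H]2[C@@](C)(C[C@@H]1OC(C)=O)[C@H](O[Si](C)(C)C(C)(C)C)CC[C@@]2(C)O[Si](C)(C)C(C)(C)C
F4 | step 6 | (R)-4-benzyl-3-[(4-methoxybenzyloxy)acetyl]oxazolidin-2-one | C1[C@H](N(C(=O)O1)C(=O)COCc2ccc(OC)cc2)Cc3ccccc3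
F5 | step 6 | (R)-4-benzyl-3-[(2S,4E,8R)-8-(tert-butyldimethylsilyloxy)-2-(4-methoxybenzyloxy)-4,8-dimethyldeca-4,9-dienoyl]oxazolidin-2-one | C=C[C@](C)(O[Si](C)(C)C(C)(C)C)CC/C=C(\C)C[C@H](OCc1ccc(OC)cc1)C(=O)N1[C@H](Cc2ccccc2)COC1=O
F6 | step 6 | (2S,4E,8R)-8-(tert-butyldimethylsilyloxy)-2-(4-methoxybenzyloxy)-4,8-dimethyldeca-4,9-dien-1-ol | C=C[C@](C)(O[Si](C)(C)C(C)(C)C)CC/C=C(\C)C[C@H](OCc1ccc(OC)cc1)CO
F7 | step 6 | methyl (2Z,4S,6E,10R)-10-(tert-butyldimethylsilyloxy)-4-(4-methoxybenzyloxy)-6,10-dimethyl-2-[(trimethylsilyl)methyl]dodeca-2,6,11-trienoate | C=C[C@](C)(O[Si](C)(C)C(C)(C)C)CC/C=C(\C)C[C@H](OCc1ccc(OC)cc1)/C=C(\C[Si](C)(C)C)C(=O)OC
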